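**Retrosynthetic overview**
1. The target 25 comes from the 8α-alcohol 20 by esterification at O8 and global desilylation; 20 comes from the cis-decalone 17 by C5 epimerisation and hydration of the C8=C9 alkene.
2. Key disconnection: ring A of 17 is opened to the cis-fused α-silyloxycyclobutanone 15 plus ethylene, i.e. a rhodium-catalysed C–C activation/insertion across C4–C1 that makes C1–C2 and C3–C4 together.
3. Enabling feature: the strained four-membered ring C1–C4–C5–C10, whose C4(=O)–C1 bond carries the oxygen on C1 and ends at the quaternary C10 (no β-hydrogen); C1 and C10 pass through unchanged and C5 stays epimerisable.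
4. 15 comes from anti-SN2′ delivery of the acrylate to C7 with loss of the C9 pivalate, α-oxygenation at C1 and dechlorination of the Diels–Alder adduct 9 of dichlorocyclobutenone 4 and the 1,4-dioxygenated diene 8.
5. Ring order: four-membered ring (step 1), then ring B by Diels–Alder (step 5), then ring A by two-carbon expansion of the four-membered ring (step 10).

Key step: step 10

Remark: eudesmane locants are used throughout (ring A = C1–C5, C10; ring B = C5–C10; C11–C13 = acrylate side chain), α/β mean opposite to/same side as the C10 methyl, and the bicyclic cyclobutanones carry the same locants.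

Step 1
Reactants: 1 propyne; 2 trichloroacetyl chloride
Product: 4 4,4-dichloro-3-methylcyclobut-2-en-1-one, via dichloroketene 3 (not isolated)
Conditions: Zn(Cu), POCl3, Et2O, 25 °C
Reagents that add atoms: none
Why: Zinc dehalogenation of 2 generates dichloroketene, which should undergo the regioselective thermal ketene–alkyne [2+2] cycloaddition (carbonyl carbon to the terminal alkyne carbon) without forming a stereocentre.

Step 2
Reactants: 5 (Z)-but-2-ene-1,4-diol
Product: 6 (Z)-4-hydroxybut-2-en-1-yl pivalate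
Conditions: PivCl (0.5 equiv), Et3N, DMAP (cat), CH2Cl2, −20 °C
Reagents that add atoms: pivaloyl chloride CC(C)(C)C(=O)Cl
Why: Mono-esterification of the symmetric diol used in excess; the hindered pivalate is chosen because it should survive the later enolate chemistry and then serve as the allylic leaving group.

Step 3
Reactants: 6 (Z)-4-hydroxybut-2-en-1-yl pivalate
Product: 7 (E)-4-oxobut-2-en-1-yl pivalate
Conditions: MnO2, CH2Cl2, 25 °C
Reagents that add atoms: none
Why: Allylic alcohol oxidation with MnO2, the enal equilibrating to the (E)-isomer, whose geometry is in any case lost when the C2–C3 bond becomes single in step 4.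

Step 4
Reactants: 7 (E)-4-oxobut-2-en-1-yl pivalate
Product: 8 (1E,3E)-4-(tert-butyldimethylsilyloxy)buta-1,3-dien-1-yl pivalate
Conditions: TBSOTf, Et3N, Et2O, 0 to 25 °C
Reagents that add atoms: tert-butyldimethylsilyl triflate CC(C)(C)[Si](C)(C)OS(=O)(=O)C(F)(F)F
Why: Silyl dienol ether formation by γ-deprotonation of the s-trans enal should give mainly the (1E,3E)-diene, the only isomer expected to react readily in step 5.

Step 5
Reactants: 4 4,4-dichloro-3-methylcyclobut-2-en-1-one; 8 (1E,3E)-4-(tert-butyldimethylsilyloxy)buta-1,3-dien-1-yl pivalate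
Product: 9 8,8-dichloro-1-methyl-7-oxo-5-(tert-butyldimethylsilyloxy)bicyclo[4.2.0]oct-3-en-2-yl pivalate (cis-fused; 6α-OTBS, 9α-OPiv, 10β-CH3, 5β-H, cyclobutanone carbons C1/C4 on the α-face)
Conditions: oxazaborolidinium catalyst from (S)-α,α-diphenylprolinol, o-tolylboroxine and HNTf2 (20 mol %), CH2Cl2, −78 to −40 °C
Reagents that add atoms: none
Why: Catalytic enantioselective Diels–Alder reaction of a strained cyclobutenone: the silyloxy terminus (stronger donor) should bond to the α-carbon C5 and the pivaloyloxy terminus to the β-carbon C10, the endo transition state places both oxygens cis to the cyclobutanone ring and trans to the angular methyl and H5, and the chiral Lewis acid selects the enone face, so that C5, C6, C9 and the quaternary C10 are set together.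

Step 6
Reactants: 9 Diels–Alder adduct
Product: 10 1-methyl-7-oxo-5-(tert-butyldimethylsilyloxy)bicyclo[4.2.0]oct-3-en-2-yl pivalate (stereodescriptors as in 9)
Conditions: Zn dust, AcOH, 25 °C
Reagents that add atoms: none
Why: Reductive dechlorination of the α,α-dichloroketone with zinc, under which the silyl ether, pivalate and alkene should be inert and no stereocentre changes.

Step 7
Reactants: 10 dechlorinated cyclobutanone
Product: 11 8-hydroxy-1-methyl-7-oxo-5-(tert-butyldimethylsilyloxy)bicyclo[4.2.0]oct-3-en-2-yl pivalate (new hydroxyl on C1, 1β, cis to the angular methyl)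
Conditions: KN(SiMe3)2, THF, −78 °C; 3-phenyl-2-(phenylsulfonyl)oxaziridine; AcOH quench
Reagents that add atoms: 3-phenyl-2-(phenylsulfonyl)oxaziridine O=S(=O)(c1ccccc1)N1OC1c1ccccc1
Why: Kinetic deprotonation at the only α-methylene (C1) and enolate oxidation by the N-sulfonyloxaziridine from the exo face of the cis-bicyclo[4.2.0] skeleton (away from ring B) should place the hydroxyl cis to the angular methyl (1β), which is also the thermodynamically preferred arrangement.

Step 8
Reactants: 11 α-ketol
Product: 12 5,8-bis(tert-butyldimethylsilyloxy)-1-methyl-7-oxobicyclo[4.2.0]oct-3-en-2-yl pivalate (1β-OTBS, 6α-OTBS, 9α-OPiv)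
Conditions: TBSOTf, 2,6-lutidine, CH2Cl2, −78 to 0 °C
Reagents that add atoms: tert-butyldimethylsilyl triflate CC(C)(C)[Si](C)(C)OS(=O)(=O)C(F)(F)F
Why: Silyl protection of the hindered α-ketol should block α-ketol rearrangement and fix the C1 configuration.

Step 9
Reactants: 12 bis-silyl cyclobutanone pivalate; 13 methyl 2-bromoacrylate
Product: 15 methyl 2-[5,8-bis(tert-butyldimethylsilyloxy)-1-methyl-7-oxobicyclo[4.2.0]oct-2-en-4-yl]acrylate (1β-OTBS, 6α-OTBS, 7β-side chain, 10β-CH3, 5β-H, C8=C9), via vinylcuprate 14 (not isolated)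
Conditions: n-Bu2CuLi (from n-BuLi, CuI), THF, −78 °C, then 13; then 12, −78 to −40 °C; NH4Cl work-up
Reagents that add atoms: none
Why: Anti-selective SN2′ allylic substitution by the α-(methoxycarbonyl)vinyl cuprate: attack at C7 anti to the 9α-pivalate (direct attack at the neopentylic C9 being disfavoured) should install the acrylate on the β-face, trans to the 6α-silyloxy group, and move the alkene to C8=C9.

Step 10
Reactants: 15 cyclobutanone acrylate; 16 ethylene
Product: 17 methyl 1β,6α-bis(tert-butyldimethylsilyloxy)-4-oxo-15-nor-5β-eudesma-8,11(13)-dien-12-oate (cis-decalone, 7α-H)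
Conditions: [Rh(C2H4)2Cl]2 (5 mol %), P(3,5-(CF3)2C6H3)3 (24 mol %), 2-amino-3-picoline (0.3 equiv), ethylene (10 bar), 1,4-dioxane, 130 °C
Reagents that add atoms: none
Why: Proposed new method: monovalent rhodium, helped by reversible ketimine formation with 2-amino-3-picoline, should add oxidatively into the strained C4(acyl)–C1 bond, ethylene should insert into the Rh–acyl bond (new C3–C4 bond) and C(sp3)–C(sp3) reductive elimination should then form C1–C2, so that the four-membered ring grows by two carbons in one catalytic cycle. The closest known reaction types are the rhodium-catalysed intramolecular cut-and-sew carboacylation of tethered olefins by cyclobutanones and the intermolecular insertion of ethylene into the C1–C2 bond of 1-indanones; intermolecular ethylene insertion into a saturated α-silyloxycyclobutanone has not been shown. Ring A is closed in a formal [4+2] mode (the C1–C10–C5–C4 unit plus ethylene), giving a six-membered ketone cis-fused to ring B. No stereocentre is created: C1 should be retained because oxidative addition and reductive elimination both go with retention, C10 is untouched and C5 is corrected in step 11. The step needs cleavage of C4–C1 rather than C4–C5 and insertion rather than decarbonylation: the oxygen on C1 should favour metal insertion at that bond, the Rh–C1 bond has no β-hydrogen because C10 is quaternary whereas a metal on C5 would be flanked by β-hydrogen and β-silyloxy groups and can only revert, and ethylene pressure together with the aminopyridine should suppress CO loss. The ring alkene and the 7β-acrylate cannot reach the metallacycle on the α-face without forming three-membered, four-membered or trans-bridged rings, so they should remain spectators.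

Step 11
Reactants: 17 cis-decalone
Product: 18 methyl 1β,6α-bis(tert-butyldimethylsilyloxy)-4-oxo-15-nor-5α-eudesma-8,11(13)-dien-12-oate (trans-decalone)
Conditions: DBU (0.2 equiv), toluene, 25 °C
Reagents that add atoms: none
Why: Base-mediated epimerisation α to the C4 ketone should funnel the cis-decalone (and any cis/trans mixture from step 10) into the thermodynamically favoured trans-fused isomer with 5α-H, in which the C6 and C7 substituents are equatorial.

Step 12
Reactants: 18 trans-decalone
Product: 19 methyl 8α,9α-epoxy-1β,6α-bis(tert-butyldimethylsilyloxy)-4-oxo-15-nor-5α-eudesm-11(13)-en-12-oate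
Conditions: mCPBA, NaHCO3, CH2Cl2, 0 °C
Reagents that add atoms: 3-chloroperoxybenzoic acid O=C(OO)c1cccc(Cl)c1
Why: Prilezhaev epoxidation of the only electron-rich alkene (C8=C9) from the α-face, the β-face being shielded by the axial C10 methyl and the 7β side chain, while the electron-poor acrylate and the hindered ketone should survive.

Step 13
Reactants: 19 8α,9α-epoxide
Product: 20 methyl 8α-hydroxy-1β,6α-bis(tert-butyldimethylsilyloxy)-4-oxo-15-nor-5α-eudesm-11(13)-en-12-oate
Conditions: Cp2TiCl2 (10 mol %), Mn dust, 2,4,6-collidine hydrochloride, 1,4-cyclohexadiene, THF, 25 °C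
Reagents that add atoms: none
Why: Titanocene-catalysed reductive epoxide opening (electron transfer from trivalent titanium, then hydrogen-atom transfer): homolysis of the more congested C9–O bond next to the quaternary C10 should leave the oxygen on C8 with its α-configuration untouched, giving the equatorial 8α-alcohol.

Step 14
Reactants: 21 methyl 2-(hydroxymethyl)acrylate
Product: 22 methyl 2-[(tert-butyldimethylsilyloxy)methyl]acrylate
Conditions: TBSCl, imidazole, DMF, 25 °C
Reagents that add atoms: tert-butyldimethylsilyl chloride CC(C)(C)[Si](C)(C)Cl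
Why: Standard silylation (protection) of the primary allylic alcohol.

Step 15
Reactants: 22 methyl 2-[(tert-butyldimethylsilyloxy)methyl]acrylate
Product: 23 2-[(tert-butyldimethylsilyloxy)methyl]acrylic acid
Conditions: LiOH, THF–H2O, 0 °C; then dilute HCl
Reagents that add atoms: lithium hydroxide [Li+].[OH-]
Why: Ester saponification at 0 °C, under which the silyl ether and the acrylate double bond should survive.

Step 16
Reactants: 20 8α-alcohol; 23 2-[(tert-butyldimethylsilyloxy)methyl]acrylic acid
Product: 24 methyl 1β,6α-bis(tert-butyldimethylsilyloxy)-8α-{2-[(tert-butyldimethylsilyloxy)methyl]acryloyloxy}-4-oxo-15-nor-5α-eudesm-11(13)-en-12-oate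
Conditions: EDC·HCl, DMAP, CH2Cl2, 25 °C
Reagents that add atoms: none
Why: Steglich-type carbodiimide esterification of the single free hydroxyl, which keeps the C8 configuration because the C8–O bond is not touched.

Step 17
Reactants: 24 tris-silyl ether
Product: 25 methyl 1β,6α-dihydroxy-8α-[2-(hydroxymethyl)acryloyloxy]-4-oxo-15-nor-5α-eudesm-11(13)-en-12-oate (CNP0144895.1)
Conditions: HF·pyridine, THF–pyridine, 0 to 25 °C
Reagents that add atoms: none
Why: Global desilylation with buffered HF·pyridine, mildly acidic conditions that should avoid retro-aldol or β-elimination of the β-hydroxy ketone and conjugate addition to the two acrylates.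

**Compound list**
1 | propyne | CC#C | starting material
2 | trichloroacetyl chloride | ClC(=O)C(Cl)(Cl)Cl | starting material
3 | dichloroketene | ClC(Cl)=C=O | intermediate
4 | 4,4-dichloro-3-methylcyclobut-2-en-1-one | CC1=CC(=O)C1(Cl)Cl | intermediate
5 | (Z)-but-2-ene-1,4-diol | OC/C=C\CO | starting material
6 | (Z)-4-hydroxybut-2-en-1-yl pivalate | CC(C)(C)C(=O)OC/C=C\CO | intermediate
7 | (E)-4-oxobut-2-en-1-yl pivalate | CC(C)(C)C(=O)OC/C=C/C=O | intermediate
8 | (1E,3E)-4-(tert-butyldimethylsilyloxy)buta-1,3-dien-1-yl pivalate | CC(C)(C)C(=O)O/C=C/C=C/O[Si](C)(C)C(C)(C)C | intermediate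
9 | 8,8-dichloro-1-methyl-7-oxo-5-(tert-butyldimethylsilyloxy)bicyclo[4.2.0]oct-3-en-2-yl pivalate (6α-OTBS, 9α-OPiv, 10β-CH3, 5β-H) | CC(C)(C)C(=O)O[C@@H]1C=C[C@H](O[Si](C)(C)C(C)(C)C)[C@@H]2C(=O)C(Cl)(Cl)[C@]12C | intermediate
10 | 1-methyl-7-oxo-5-(tert-butyldimethylsilyloxy)bicyclo[4.2.0]oct-3-en-2-yl pivalate | CC(C)(C)C(=O)O[C@@H]1C=C[C@H](O[Si](C)(C)C(C)(C)C)[C@@H]2C(=O)C[C@]12C | intermediate
11 | 8-hydroxy-1-methyl-7-oxo-5-(tert-butyldimethylsilyloxy)bicyclo[4.2.0]oct-3-en-2-yl pivalate (1β-OH) | CC(C)(C)C(=O)O[C@@H]1C=C[C@H](O[Si](C)(C)C(C)(C)C)[C@@H]2C(=O)[C@@H](O)[C@]12C | intermediate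
12 | 5,8-bis(tert-butyldimethylsilyloxy)-1-methyl-7-oxobicyclo[4.2.0]oct-3-en-2-yl pivalate | CC(C)(C)C(=O)O[C@@H]1C=C[C@H](O[Si](C)(C)C(C)(C)C)[C@@H]2C(=O)[C@@H](O[Si](C)(C)C(C)(C)C)[C@]12C | intermediate
13 | methyl 2-bromoacrylate | C=C(Br)C(=O)OC | starting material
14 | lithium butyl[1-(methoxycarbonyl)vinyl]cuprate | [Li+].CCCC[Cu-]C(=C)C(=O)OC | intermediate
15 | methyl 2-[5,8-bis(tert-butyldimethylsilyloxy)-1-methyl-7-oxobicyclo[4.2.0]oct-2-en-4-yl]acrylate (1β,6α-bis-OTBS, 7β-side chain, 5β-H) | COC(=O)C(=C)[C@@H]1C=C[C@@]2(C)[C@H](O[Si](C)(C)C(C)(C)C)C(=O)[C@H]2[C@H]1O[Si](C)(C)C(C)(C)C | intermediate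
16 | ethylene | C=C | starting material
17 | methyl 1β,6α-bis(tert-butyldimethylsilyloxy)-4-oxo-15-nor-5β-eudesma-8,11(13)-dien-12-oate | C1=C[C@@]2(C)[C@H](O[Si](C)(C)C(C)(C)C)CCC(=O)[C@H]2[C@@H](O[Si](C)(C)C(C)(C)C)[C@@H]1C(=C)C(=O)OC | intermediate
18 | methyl 1β,6α-bis(tert-butyldimethylsilyloxy)-4-oxo-15-nor-5α-eudesma-8,11(13)-dien-12-oate | C1=C[C@@]2(C)[C@H](O[Si](C)(C)C(C)(C)C)CCC(=O)[C@@H]2[C@@H](O[Si](C)(C)C(C)(C)C)[C@@H]1C(=C)C(=O)OC | intermediate
19 | methyl 8α,9α-epoxy-1β,6α-bis(tert-butyldimethylsilyloxy)-4-oxo-15-nor-5α-eudesm-11(13)-en-12-oate | [C@H]12O[C@H]1[C@@]3(C)[C@H](O[Si](C)(C)C(C)(C)C)CCC(=O)[C@@H]3[C@@H](O[Si](C)(C)C(C)(C)C)[C@@H]2C(=C)C(=O)OC | intermediate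
20 | methyl 8α-hydroxy-1β,6α-bis(tert-butyldimethylsilyloxy)-4-oxo-15-nor-5α-eudesm-11(13)-en-12-oate | O[C@H]1C[C@@]2(C)[C@H](O[Si](C)(C)C(C)(C)C)CCC(=O)[C@@H]2[C@@H](O[Si](C)(C)C(C)(C)C)[C@@H]1C(=C)C(=O)OC | intermediate
21 | methyl 2-(hydroxymethyl)acrylate | C=C(CO)C(=O)OC | starting material
22 | methyl 2-[(tert-butyldimethylsilyloxy)methyl]acrylate | C=C(CO[Si](C)(C)C(C)(C)C)C(=O)OC | intermediate
23 | 2-[(tert-butyldimethylsilyloxy)methyl]acrylic acid | C=C(CO[Si](C)(C)C(C)(C)C)C(=O)O | intermediate
24 | methyl 1β,6α-bis(tert-butyldimethylsilyloxy)-8α-{2-[(tert-butyldimethylsilyloxy)methyl]acryloyloxy}-4-oxo-15-nor-5α-eudesm-11(13)-en-12-oate | C=C(CO[Si](C)(C)C(C)(C)C)C(=O)O[C@H]1C[C@@]2(C)[C@H](O[Si](C)(C)C(C)(C)C)CCC(=O)[C@@H]2[C@@H](O[Si](C)(C)C(C)(C)C)[C@@H]1C(=C)C(=O)OC | intermediate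
25 | methyl 1β,6α-dihydroxy-8α-[2-(hydroxymethyl)acryloyloxy]-4-oxo-15-nor-5α-eudesm-11(13)-en-12-oate (CNP0144895.1) | C=C(CO)C(=O)O[C@H]1C[C@@]2(C)[C@H](O)CCC(=O)[C@@H]2[C@@H](O)[C@@H]1C(=C)C(=O)OC | target

**Step count and risks**
Total step count: 17. Longest linear sequence: 14 steps (5 to 25 through steps 2–13, 16 and 17).

Steps most likely to fail:

1. Step 10 (Proposed new method). The metallacycle may lose CO to a cyclopropane, the metal may enter the C4–C5 bond, ethylene may fail to insert, or the ring alkene may migrate under the hot rhodium conditions. Fallback: the ring expansion is given up and the six-membered ketone is used directly as the dienophile. The route sets out from diene 8, which would be combined with the known enone (R)-4-(tert-butyldimethylsilyloxy)-3-methylcyclohex-2-en-1-one F1 in a high-pressure (about 13 kbar, CH2Cl2) or EtAlCl2-promoted Diels–Alder reaction. The diene should add endo and anti to the C1 silyloxy group to give the cis-decalone pivalate (9α-pivaloyloxy-1β,6α-bis(tert-butyldimethylsilyloxy)-15-nor-5β-eudesm-7-en-4-one) F2. Anti-SN2′ substitution of F2 with cuprate 14 under the conditions of step 9 would then return to the route at 17.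

2. Step 5. Facial discrimination by the chiral Lewis acid may be insufficient, or the acid may erode the silyl dienol ether. Fallback: enantiocontrol is moved from catalysis to a kinetic resolution. Setting out from 4 and 8, an uncatalysed thermal Diels–Alder reaction would give 9 together with its enantiomer ent-9 F3. Steps 6 and 7 run on the racemate would give 10 with ent-10 F4 and then 11 with ent-11 F5. A lipase (screened with vinyl acetate in MTBE) would acetylate the unwanted ketol to the acetate of ent-11 F6 and leave 11, where the route is rejoined.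

3. Step 13. Homolysis may occur at C8–O instead of C9–O, or the β-titanoxy radical may be deoxygenated back to alkene 18. Fallback: the oxygen at C8 is installed by dihydroxylation and the C9 oxygen is removed afterwards. Setting out from 18, OsO4 (cat)/NMO should dihydroxylate C8=C9 from the α-face to the 8α,9α-diol F7. The equatorial C8 hydroxyl would be esterified selectively with acid 23 (EDC·HCl, DMAP) to the 8-ester 9α-alcohol F8. The axial C9 hydroxyl would be converted with 1,1′-thiocarbonyldiimidazole into the 9-O-(imidazol-1-ylthiocarbonyl) derivative F9, and Barton–McCombie deoxygenation with (Me3Si)3SiH/AIBN would return to the route at 24.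

**Further compounds**
F1 | step 10 | (R)-4-(tert-butyldimethylsilyloxy)-3-methylcyclohex-2-en-1-one | CC1=CC(=O)CC[C@H]1O[Si](C)(C)C(C)(C)C
F2 | step 10 | 9α-pivaloyloxy-1β,6α-bis(tert-butyldimethylsilyloxy)-15-nor-5β-eudesm-7-en-4-one | CC(C)(C)C(=O)O[C@@H]1C=C[C@H](O[Si](C)(C)C(C)(C)C)[C@@H]2C(=O)CC[C@@H](O[Si](C)(C)C(C)(C)C)[C@]12C
F3 | step 5 | ent-9 | CC(C)(C)C(=O)O[C@H]1C=C[C@@H](O[Si](C)(C)C(C)(C)C)[C@H]2C(=O)C(Cl)(Cl)[C@@]12C
F4 | step 5 | ent-10 | CC(C)(C)C(=O)O[C@H]1C=C[C@@H](O[Si](C)(C)C(C)(C)C)[C@H]2C(=O)C[C@@]12C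
F5 | step 5 | ent-11 | CC(C)(C)C(=O)O[C@H]1C=C[C@@H](O[Si](C)(C)C(C)(C)C)[C@H]2C(=O)[C@H](O)[C@@]12C
F6 | step 5 | acetate of ent-11 | CC(C)(C)C(=O)O[C@H]1C=C[C@@H](O[Si](C)(C)C(C)(C)C)[C@H]2C(=O)[C@H](OC(C)=O)[C@@]12C
F7 | step 13 | methyl 8α,9α-dihydroxy-1β,6α-bis(tert-butyldimethylsilyloxy)-4-oxo-15-nor-5α-eudesm-11(13)-en-12-oate | O[C@H]1[C@@H](O)[C@@]2(C)[C@H](O[Si](C)(C)C(C)(C)C)CCC(=O)[C@@H]2[C@@H](O[Si](C)(C)C(C)(C)C)[C@@H]1C(=C)C(=O)OC
F8 | step 13 | 9α-hydroxy derivative of 24 | C=C(CO[Si](C)(C)C(C)(C)C)C(=O)O[C@H]1[C@@H](O)[C@@]2(C)[C@H](O[Si](C)(C)C(C)(C)C)CCC(=O)[C@@H]2[C@@H](O[Si](C)(C)C(C)(C)C)[C@@H]1C(=C)C(=O)OC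
F9 | step 13 | 9α-O-(imidazol-1-ylthiocarbonyl) derivative of F8 | C=C(CO[Si](C)(C)C(C)(C)C)C(=O)O[C@H]1[C@@H](OC(=S)n3ccnc3)[C@@]2(C)[C@H](O[Si](C)(C)C(C)(C)C)CCC(=O)[C@@H]2[C@@H](O[Si](C)(C)C(C)(C)C)[C@@H]1C(=C)C(=O)OC
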